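Each outer ring is a cyclised 1,3,5-triketone whose ring C=O between the CMe2 carbon and the acyl-bearing carbon sits at ester level, so the ring bond from the acyl-bearing carbon to that C=O is a Claisen bond. Everything rests on cutting this bond in both wings and masking each resulting triketo ester as a 4-pyranone. In one operation hydroxide opens both pyranones and each central methylene closes onto its CMe2CO2Me ester, forming both carbocycles. The precursor is the tri-O-benzyl butyrophenone core carrying two (4-oxopyran-3-yl)methyl arms, one 6-methyl and one 6-ethyl, each with a 2-C(CH3)2CO2CH3 group.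

Key step: step 11

Remark (protection): the three phenols of the central ring are carried as benzyl ethers, so that the last step is a neutral hydrogenolysis; 1,3,5-tris(benzyloxy)benzene is taken as a purchasable compound.
Remark (drawing): enolisable compounds are drawn in one tautomeric form; the target has no stereocentre.
Abbreviations: Bn = benzyl; TBS = tert-butyldimethylsilyl; MePyr-CH2 = [2-(1-methoxy-2-methyl-1-oxopropan-2-yl)-6-methyl-4-oxo-4H-pyran-3-yl]methyl; EtPyr-CH2 = the 6-ethyl analogue.

Step 1
Reactants: 1 methyl isobutyrate; 2 acrolein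
Product: 3 methyl 3-hydroxy-2,2-dimethylpent-4-enoate (racemic)
Conditions: LDA, THF, −78 °C; then 2, −78 °C; aq NH4Cl
Reagents that add atoms: none
Why: Directed aldol addition, in which the lithium enolate of the α-branched ester adds 1,2 to acrolein; the carbinol centre forms as a racemate and is erased in step 2.

Step 2
Reactants: 3 methyl 3-hydroxy-2,2-dimethylpent-4-enoate
Product: 4 methyl 2,2-dimethyl-3-oxopent-4-enoate
Conditions: Dess–Martin periodinane, CH2Cl2, 0 °C to rt; used without storage
Reagents that add atoms: none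
Why: Dess–Martin oxidation of a secondary allylic alcohol to the vinyl ketone under neutral conditions that spare the ester, the quaternary α-carbon excluding enolisation or double-bond migration.

Step 3
Reactants: 5 1,3,5-tris(benzyloxy)benzene; 4 methyl 2,2-dimethyl-3-oxopent-4-enoate
Product: 6 methyl 2,2-dimethyl-3-oxo-5-[2,4,6-tris(benzyloxy)phenyl]pentanoate
Conditions: Sc(OTf)3 (10 mol%), MeCN, rt; 5 in excess (2.5 equiv, recovered)
Reagents that add atoms: none
Why: Lewis-acid-catalysed Friedel–Crafts conjugate addition, in which Sc(OTf)3 chelates the 1,3-dicarbonyl unit of 4 and the trialkoxyarene attacks the terminal CH2, the excess of 5 holding the reaction at the mono-adduct.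

Step 4
Reactants: 6 methyl 2,2-dimethyl-3-oxo-5-[2,4,6-tris(benzyloxy)phenyl]pentanoate
Product: 7 methyl (Z)-3-(tert-butyldimethylsilyloxy)-2,2-dimethyl-5-[2,4,6-tris(benzyloxy)phenyl]pent-3-enoate
Conditions: TBSOTf, Et3N, CH2Cl2, 0 °C
Reagents that add atoms: tert-butyldimethylsilyl triflate, CC(C)(C)[Si](C)(C)OS(=O)(=O)C(F)(F)F
Why: Soft enolisation with a silyl triflate and an amine gives a single regioisomer because only the CH2 side of the ketone carries hydrogen, and the Z geometry is expected because it keeps the arylmethyl group away from the quaternary carbon (either geometry would serve in step 5).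

Step 5
Reactants: 7 methyl (Z)-3-(tert-butyldimethylsilyloxy)-2,2-dimethyl-5-[2,4,6-tris(benzyloxy)phenyl]pent-3-enoate; 8 2,2,6-trimethyl-4H-1,3-dioxin-4-one
Product: 10 methyl 2-methyl-2-(6-methyl-4-oxo-3-{[2,4,6-tris(benzyloxy)phenyl]methyl}-4H-pyran-2-yl)propanoate, via silyloxy-dihydropyranone cycloadduct 9 (not isolated)
Conditions: PhMe, 110 °C (8 in excess, acetone distilled off); then p-TsOH·H2O (cat.), 50 °C
Reagents that add atoms: none
Why: Thermal retro-[4+2] of the dioxinone releases acetylketene, which undergoes an inverse-demand hetero-Diels–Alder reaction with the silyl enol ether (enol CH carbon to the ketene carbon, acyl oxygen to the silyloxy carbon), and acid then eliminates silanol to the aromatic 4-pyranone, so the two transient stereocentres of 9 are lost.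

Step 6
Reactants: 10 methyl 2-methyl-2-(6-methyl-4-oxo-3-{[2,4,6-tris(benzyloxy)phenyl]methyl}-4H-pyran-2-yl)propanoate; 4 methyl 2,2-dimethyl-3-oxopent-4-enoate
Product: 11 methyl 5-[2,4,6-tris(benzyloxy)-3-(MePyr-CH2)phenyl]-2,2-dimethyl-3-oxopentanoate
Conditions: Sc(OTf)3 (20 mol%), MeCN, rt to 40 °C; 4 (1.05 equiv) added slowly
Reagents that add atoms: none
Why: The same Friedel–Crafts conjugate addition at one of the two equivalent free positions of 10; a third addition is disfavoured by the near-stoichiometric enone and because both benzyloxy groups flanking the last C–H are then buttressed out of conjugation.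

Step 7
Reactants: 11 methyl 5-[2,4,6-tris(benzyloxy)-3-(MePyr-CH2)phenyl]-2,2-dimethyl-3-oxopentanoate
Product: 12 methyl (Z)-5-[2,4,6-tris(benzyloxy)-3-(MePyr-CH2)phenyl]-3-(tert-butyldimethylsilyloxy)-2,2-dimethylpent-3-enoate
Conditions: TBSOTf (1.2 equiv), Et3N, CH2Cl2, −20 to 0 °C; cold aq NaHCO3 work-up
Reagents that add atoms: tert-butyldimethylsilyl triflate, CC(C)(C)[Si](C)(C)OS(=O)(=O)C(F)(F)F
Why: Soft enolisation as in step 4; any silylation at the pyranone oxygen or its 6-methyl group is reversible and should be undone by the bicarbonate wash, because C-protonation of a 2-methylene-2H-pyran restores the aromatic pyranone, whereas the hindered silyl enol ether survives aqueous work-up.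

Step 8
Reactants: 13 Meldrum's acid; 14 propanoyl chloride
Product: 15 5-(1-hydroxypropylidene)-2,2-dimethyl-1,3-dioxane-4,6-dione
Conditions: pyridine, CH2Cl2, 0 °C to rt; aq HCl wash
Reagents that add atoms: none
Why: C-acylation of the acidic methylene of Meldrum's acid by an acid chloride gives the enolised acyl Meldrum's acid, a standard thermal precursor of an acylketene.

Step 9
Reactants: 12 methyl (Z)-5-[2,4,6-tris(benzyloxy)-3-(MePyr-CH2)phenyl]-3-(tert-butyldimethylsilyloxy)-2,2-dimethylpent-3-enoate; 15 5-(1-hydroxypropylidene)-2,2-dimethyl-1,3-dioxane-4,6-dione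
Product: 17 1,3,5-tris(benzyloxy)-2-(MePyr-CH2)-4-(EtPyr-CH2)benzene, via silyloxy-dihydropyranone cycloadduct 16 (not isolated)
Conditions: PhMe, 110 °C (15 in excess); then p-TsOH·H2O (cat.), 50 °C
Reagents that add atoms: none
Why: Thermolysis of the acyl Meldrum's acid (loss of acetone and CO2) gives propionylketene, which repeats the hetero-Diels–Alder and silanol-elimination sequence of step 5 and fixes the ethyl group of the second wing, the first pyranone being inert to the ketene.

Step 10
Reactants: 17 1,3,5-tris(benzyloxy)-2-(MePyr-CH2)-4-(EtPyr-CH2)benzene; 18 butanoic acid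
Product: 19 1-[2,4,6-tris(benzyloxy)-3-(MePyr-CH2)-5-(EtPyr-CH2)phenyl]butan-1-one
Conditions: 18 and TFAA premixed, CH2Cl2, 0 °C to rt
Reagents that add atoms: none
Why: Friedel–Crafts acylation by the mixed butanoic trifluoroacetic anhydride at the only remaining aromatic C–H of the central ring, which is activated by two ortho and one para alkoxy groups, under metal-free conditions that spare benzyl ethers, esters and pyranones.

Step 11
Reactants: 19 1-[2,4,6-tris(benzyloxy)-3-(MePyr-CH2)-5-(EtPyr-CH2)phenyl]butan-1-one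
Product: 21 1-[2,4,6-tris(benzyloxy)-3-[(5-acetyl-2,6-dihydroxy-3,3-dimethyl-4-oxocyclohexa-1,5-dien-1-yl)methyl]-5-[(2,6-dihydroxy-3,3-dimethyl-4-oxo-5-propanoylcyclohexa-1,5-dien-1-yl)methyl]phenyl]butan-1-one, via bis-triketone diester 20 (not isolated)
Conditions: KOH (excess), THF–MeOH–H2O, 50 °C; then 1 M HCl
Reagents that add atoms: water (delivered as hydroxide), O
Why: Hydroxide adds in conjugate fashion to C6 (or C2) of each 4-pyranone and the ring O–C bond breaks, giving in either case the same enolate of the triketone RCO–CH2–CO–CH(CH2Ar)–CO–CMe2–CO2Me (20); its C5 methylene, flanked by two ketones, then acylates the CMe2-bound methyl ester with loss of methoxide, which makes the bond between the acyl-bearing carbon and the C=O next to CMe2 in each wing. The closest known reaction type is the base-induced opening of 4-pyranone esters to tricarbonyl anions followed by Claisen (Dieckmann) recyclisation, as used in polyketide-type syntheses of acylphloroglucinols. Each carbocycle closes in a 6-exo-trig mode (enolate carbon onto the exocyclic ester C=O), and no stereocentre is created because both rings end as fully enolised, conjugated triketones. The step needs Claisen closure to beat aldol closure, ester hydrolysis and retro-Claisen cleavage: the carbon between ester and ketone is quaternary, so the aldol path that turns ordinary triketo esters into resorcinols has no enolisable site, the ketone beside CMe2 is hindered and held in an enolate, and the neopentyl-type ester should be attacked faster by the internal carbanion than by external hydroxide. The product leaves all equilibria as its acyl-trione anion, and the fully benzylated central ring cannot form a quinone methide, so the methylene bridges should not scramble in base.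

Step 12
Reactants: 21 1-[2,4,6-tris(benzyloxy)-3-[(5-acetyl-2,6-dihydroxy-3,3-dimethyl-4-oxocyclohexa-1,5-dien-1-yl)methyl]-5-[(2,6-dihydroxy-3,3-dimethyl-4-oxo-5-propanoylcyclohexa-1,5-dien-1-yl)methyl]phenyl]butan-1-one
Product: 22 1-[3-[(5-acetyl-2,6-dihydroxy-3,3-dimethyl-4-oxocyclohexa-1,5-dien-1-yl)methyl]-5-[(2,6-dihydroxy-3,3-dimethyl-4-oxo-5-propanoylcyclohexa-1,5-dien-1-yl)methyl]-2,4,6-trihydroxyphenyl]butan-1-one (target)
Conditions: H2 (1 atm), Pd/C, EtOAc–MeOH, rt
Reagents that add atoms: none
Why: Catalytic hydrogenolysis of the three aryl benzyl ethers under neutral conditions, which should leave the hydrogen-bonded aryl ketone and the enolised triketone wings untouched and avoids the acid- or base-induced reactions of methylene-bridged phloroglucinols.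

Compound list
1 | methyl isobutyrate | COC(=O)C(C)C | starting material
2 | acrolein | C=CC=O | starting material
3 | methyl 3-hydroxy-2,2-dimethylpent-4-enoate (racemic) | COC(=O)C(C)(C)C(O)C=C | intermediate
4 | methyl 2,2-dimethyl-3-oxopent-4-enoate | COC(=O)C(C)(C)C(=O)C=C | intermediate
5 | 1,3,5-tris(benzyloxy)benzene | c1ccc(COc2cc(OCc3ccccc3)cc(OCc3ccccc3)c2)cc1 | starting material
6 | methyl 2,2-dimethyl-3-oxo-5-[2,4,6-tris(benzyloxy)phenyl]pentanoate | COC(=O)C(C)(C)C(=O)CCc1c(OCc2ccccc2)cc(OCc2ccccc2)cc1OCc1ccccc1 | intermediate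
7 | methyl (Z)-3-(tert-butyldimethylsilyloxy)-2,2-dimethyl-5-[2,4,6-tris(benzyloxy)phenyl]pent-3-enoate | COC(=O)C(C)(C)/C(O[Si](C)(C)C(C)(C)C)=C/Cc1c(OCc2ccccc2)cc(OCc2ccccc2)cc1OCc1ccccc1 | intermediate
8 | 2,2,6-trimethyl-4H-1,3-dioxin-4-one | CC1=CC(=O)OC(C)(C)O1 | starting material
9 | methyl 2-[2-(tert-butyldimethylsilyloxy)-6-methyl-4-oxo-3-{[2,4,6-tris(benzyloxy)phenyl]methyl}-3,4-dihydro-2H-pyran-2-yl]-2-methylpropanoate (racemic diastereomer mixture, both centres lost on elimination) | COC(=O)C(C)(C)C1(O[Si](C)(C)C(C)(C)C)OC(C)=CC(=O)C1Cc1c(OCc2ccccc2)cc(OCc2ccccc2)cc1OCc1ccccc1 | intermediate (not isolated)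
10 | methyl 2-methyl-2-(6-methyl-4-oxo-3-{[2,4,6-tris(benzyloxy)phenyl]methyl}-4H-pyran-2-yl)propanoate | COC(=O)C(C)(C)C1=C(Cc2c(OCc3ccccc3)cc(OCc3ccccc3)cc2OCc2ccccc2)C(=O)C=C(C)O1 | intermediate
11 | methyl 5-[2,4,6-tris(benzyloxy)-3-(MePyr-CH2)phenyl]-2,2-dimethyl-3-oxopentanoate | COC(=O)C(C)(C)C(=O)CCc1c(OCc2ccccc2)cc(OCc2ccccc2)c(CC2=C(C(C)(C)C(=O)OC)OC(C)=CC2=O)c1OCc1ccccc1 | intermediate
12 | methyl (Z)-5-[2,4,6-tris(benzyloxy)-3-(MePyr-CH2)phenyl]-3-(tert-butyldimethylsilyloxy)-2,2-dimethylpent-3-enoate | COC(=O)C(C)(C)/C(O[Si](C)(C)C(C)(C)C)=C/Cc1c(OCc2ccccc2)cc(OCc2ccccc2)c(CC2=C(C(C)(C)C(=O)OC)OC(C)=CC2=O)c1OCc1ccccc1 | intermediate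
13 | Meldrum's acid (2,2-dimethyl-1,3-dioxane-4,6-dione) | CC1(C)OC(=O)CC(=O)O1 | starting material
14 | propanoyl chloride | CCC(Cl)=O | starting material
15 | 5-(1-hydroxypropylidene)-2,2-dimethyl-1,3-dioxane-4,6-dione | CCC(O)=C1C(=O)OC(C)(C)OC1=O | intermediate
16 | 6-ethyl analogue of cycloadduct 9 on the arene that already carries MePyr-CH2 (racemic diastereomer mixture, both centres lost on elimination) | COC(=O)C(C)(C)C1(O[Si](C)(C)C(C)(C)C)OC(CC)=CC(=O)C1Cc1c(OCc2ccccc2)cc(OCc2ccccc2)c(CC2=C(C(C)(C)C(=O)OC)OC(C)=CC2=O)c1OCc1ccccc1 | intermediate (not isolated)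
17 | 1,3,5-tris(benzyloxy)-2-(MePyr-CH2)-4-(EtPyr-CH2)benzene | COC(=O)C(C)(C)C1=C(Cc2c(OCc3ccccc3)cc(OCc3ccccc3)c(CC3=C(C(C)(C)C(=O)OC)OC(C)=CC3=O)c2OCc2ccccc2)C(=O)C=C(CC)O1 | intermediate
18 | butanoic acid | CCCC(=O)O | starting material
19 | 1-[2,4,6-tris(benzyloxy)-3-(MePyr-CH2)-5-(EtPyr-CH2)phenyl]butan-1-one (key-step precursor) | CCCC(=O)c1c(OCc2ccccc2)c(CC2=C(C(C)(C)C(=O)OC)OC(C)=CC2=O)c(OCc2ccccc2)c(CC2=C(C(C)(C)C(=O)OC)OC(CC)=CC2=O)c1OCc1ccccc1 | intermediate
20 | open-chain bis(1,3,5-triketone) diester: each pyranone of 19 replaced by CH(CO–CH2–CO–R)(CO–CMe2–CO2Me), R = methyl or ethyl (keto form drawn; the two CH centres are enolisable and undefined) | CCCC(=O)c1c(OCc2ccccc2)c(CC(C(=O)CC(C)=O)C(=O)C(C)(C)C(=O)OC)c(OCc2ccccc2)c(CC(C(=O)CC(=O)CC)C(=O)C(C)(C)C(=O)OC)c1OCc1ccccc1 | intermediate (not isolated)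
21 | tri-O-benzyl ether of the target (key-step product) | CCCC(=O)c1c(OCc2ccccc2)c(CC2=C(O)C(C)(C)C(=O)C(C(C)=O)=C2O)c(OCc2ccccc2)c(CC2=C(O)C(C)(C)C(=O)C(C(=O)CC)=C2O)c1OCc1ccccc1 | intermediate
22 | 1-[3-[(5-acetyl-2,6-dihydroxy-3,3-dimethyl-4-oxocyclohexa-1,5-dien-1-yl)methyl]-5-[(2,6-dihydroxy-3,3-dimethyl-4-oxo-5-propanoylcyclohexa-1,5-dien-1-yl)methyl]-2,4,6-trihydroxyphenyl]butan-1-one | CCCC(=O)c1c(O)c(CC2=C(O)C(C)(C)C(=O)C(C(C)=O)=C2O)c(O)c(CC2=C(O)C(C)(C)C(=O)C(C(=O)CC)=C2O)c1O | target

Total step count: 12. Longest linear sequence: 11 steps (steps 1–7 and 9–12, from methyl isobutyrate); step 8 is a one-step side branch.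

Steps most likely to fail

Step 11. Saponification of the hindered esters or retro-Claisen cleavage at the ketone beside the quaternary carbon may outrun ring closure, or one pyranone may open more slowly than the other, so that half-converted material builds up. The fallback sets out from 19 and separates the two events. Both pyranones would be opened with Ba(OH)2·8H2O in aqueous THF–MeOH at room temperature, and after cold acidification the open-chain bis-triketone diester 20 would be isolated. Both rings would then be closed with Mg(OMe)2 in dry MeOH at reflux, where no hydroxide is present and the magnesium enolate holds the central methylene next to the ester (the chelation-controlled Claisen mode of triketo esters). The fallback comes back to the route at 21 and makes no compound outside the list (F0).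

Step 7. Silylation or lateral deprotonation of the pyranone already present (its 6-methyl group is vinylogously acidic) may compete with enolisation of the arm ketone, or the new enol ether may add to a transient silyloxypyrylium ion. The fallback sets out from 10 and makes the enol silane without any enolisation. Ethynylmagnesium bromide would be added to commercial methyl 2,2-dimethyl-3-oxopropanoate (THF, −78 °C) to give methyl 3-hydroxy-2,2-dimethylpent-4-ynoate F1, and Dess–Martin oxidation would give methyl 2,2-dimethyl-3-oxopent-4-ynoate F2. Hydroarylation of this electron-poor alkyne by 10 (Pd(OAc)2 cat., TFA–CH2Cl2, 0 °C to rt) should give methyl (E)-5-[2,4,6-tris(benzyloxy)-3-(MePyr-CH2)phenyl]-2,2-dimethyl-3-oxopent-4-enoate F3 (the geometry is irrelevant). The conjugated enone deactivates the ring against a second addition. A 1,4-hydrosilylation with t-BuMe2SiH and the Karstedt catalyst Pt2[(CH2=CHSiMe2)2O]3 in PhMe at 60 °C would then place the silyl enol ether regiospecifically and come back to the route at 12.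

Step 5 (the same reaction recurs in step 9). Capture of the acylketene by the hindered enol silane may be slow, so that ketene dimerisation and loss of the silyl group take over. The fallback sets out from 7 and builds the pyranone through an ynone. A Mukaiyama aldol addition of 7 to but-2-ynal (BF3·OEt2, CH2Cl2, −78 °C) would give methyl 5-hydroxy-2,2-dimethyl-3-oxo-4-{[2,4,6-tris(benzyloxy)phenyl]methyl}oct-6-ynoate F4 as a diastereomer mixture. Dess–Martin oxidation would give methyl 2,2-dimethyl-3,5-dioxo-4-{[2,4,6-tris(benzyloxy)phenyl]methyl}oct-6-ynoate F5. Its enol oxygen should add 6-endo-dig to the ynone β-carbon under catalytic p-TsOH in PhMe, which comes back to the route at 10.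

Further compounds
F0 | step 11 | none | none
F1 | step 7 | methyl 3-hydroxy-2,2-dimethylpent-4-ynoate (racemic) | COC(=O)C(C)(C)C(O)C#C
F2 | step 7 | methyl 2,2-dimethyl-3-oxopent-4-ynoate | COC(=O)C(C)(C)C(=O)C#C
F3 | step 7 | methyl (E)-5-[2,4,6-tris(benzyloxy)-3-(MePyr-CH2)phenyl]-2,2-dimethyl-3-oxopent-4-enoate | COC(=O)C(C)(C)C(=O)/C=C/c1c(OCc2ccccc2)cc(OCc2ccccc2)c(CC2=C(C(C)(C)C(=O)OC)OC(C)=CC2=O)c1OCc1ccccc1
F4 | step 5 | methyl 5-hydroxy-2,2-dimethyl-3-oxo-4-{[2,4,6-tris(benzyloxy)phenyl]methyl}oct-6-ynoate (diastereomer mixture) | COC(=O)C(C)(C)C(=O)C(Cc1c(OCc2ccccc2)cc(OCc2ccccc2)cc1OCc1ccccc1)C(O)C#CC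
F5 | step 5 | methyl 2,2-dimethyl-3,5-dioxo-4-{[2,4,6-tris(benzyloxy)phenyl]methyl}oct-6-ynoate | COC(=O)C(C)(C)C(=O)C(Cc1c(OCc2ccccc2)cc(OCc2ccccc2)cc1OCc1ccccc1)C(=O)C#CC
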